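**Retrosynthetic overview**

- Feature: in the 2,3-dihydro-1,4-benzodioxine (O1, C2 bearing syringyl ring A, C3 bearing CH2OH, O4, C4a, C5-OMe, C7-propenol, C8a; benzo ring = ring B), C3 is bonded to the aryl ether oxygen O4, to the benzylic carbinol carbon C2 and to a carbon that can stand at the ester level. This is the alpha-aryloxy beta-hydroxy ester pattern that a diazoacetate carbon gives when it is placed between a phenol O–H and an aldehyde C=O.
- Last disconnection, O1–C8a: the dioxane ring (the only ring made; rings A and B are bought) is closed by CuI-catalysed etherification of a C8a bromide with the C2 hydroxyl. C2 is retained, so a threo chain gives the trans ring.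
- Key disconnection, O4–C3 together with C2–C3: three-component union of bromophenol 2, ethyl diazoacetate 5 and O-pivaloyl syringaldehyde 4.
- Ring B enters with its complete C7 side chain as a methyl acrylate (Wittig on 5-bromovanillin), so no C–C bond is made after the key step. One i-Bu2AlH reduction, silylation, ring closure and fluoride deprotection finish the route.

Key step: step 3

Assumption: the (S) enantiomer of the 3,3'-diiodo-BINOL ligand is taken to deliver the (2R,3S) adduct 7; this facial assignment is provisional, and the (R) ligand would be used if the opposite sense were found.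

**Route**

Step 1
Reactants: 1 3-bromo-4-hydroxy-5-methoxybenzaldehyde (5-bromovanillin)
Product: 2 methyl (E)-3-(3-bromo-4-hydroxy-5-methoxyphenyl)prop-2-enoate
Conditions: Ph3P=CHCO2Me (1.5 equiv), toluene, 100 °C
Reagents that add atoms: methyl (triphenylphosphoranylidene)acetate, COC(=O)C=P(c1ccccc1)(c1ccccc1)c1ccccc1
Why: Wittig olefination with an ester-stabilised ylide is (E)-selective and tolerates the free phenol, so ring B carries the whole C7 side chain at the ester level before the key step.

Step 2
Reactants: 3 4-hydroxy-3,5-dimethoxybenzaldehyde (syringaldehyde)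
Product: 4 4-formyl-2,6-dimethoxyphenyl 2,2-dimethylpropanoate
Conditions: t-BuCOCl, Et3N, DMAP (cat.), CH2Cl2, 0 °C to rt
Reagents that add atoms: pivaloyl chloride, CC(C)(C)C(Cl)=O
Why: DMAP-catalysed acylation of the phenol turns the para donor oxygen into an acceptor, which should raise the electrophilicity of the aldehyde for step 3.

Step 3
Reactants: 2 methyl (E)-3-(3-bromo-4-hydroxy-5-methoxyphenyl)prop-2-enoate; 4 4-formyl-2,6-dimethoxyphenyl 2,2-dimethylpropanoate (1.5 equiv); 5 ethyl diazoacetate (1.5 equiv)
Product: 7 ethyl (2R,3S)-2-{2-bromo-6-methoxy-4-[(E)-3-methoxy-3-oxoprop-1-en-1-yl]phenoxy}-3-{4-[(2,2-dimethylpropanoyl)oxy]-3,5-dimethoxyphenyl}-3-hydroxypropanoate (threo aldol ester), via oxonium ylide 6 (not isolated)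
Conditions: Rh2(OAc)4 (2 mol %), Zr(OBu)4/(S)-3,3'-diiodo-BINOL (1:2, 15 mol % Zr, premixed and stripped of butanol), 4 Å sieves, CH2Cl2, 0 °C, 5 added by syringe pump over 4 h
Reagents that add atoms: none
Why: Proposed new method: Rh2(OAc)4 takes N2 from 5 and the oxygen of phenol 2 (free or zirconium-bound) adds to the catalyst-bound carbene to give oxonium ylide 6, an enolate equivalent that should pass to a zirconium enolate and add to aldehyde 4 held on the same BINOL-bearing zirconium centre before the 1,2-proton shift that would give plain O–H insertion; the closest known reaction type is the Rh2(OAc)4/Zr(OBu)4–BINOL three-component coupling of aryl diazoacetates, alcohols and aryl aldehydes, which has not been shown for a phenol with an acceptor-only diazoacetate. No ring closes; the step forms O4–C3 and C2–C3 of the later dioxane in the open chain. C3 and C2 arise together in the aldol event: the threo (syn) relation should follow from the closed six-membered transition state of a zirconium enolate, which is syn-selective from either enolate geometry, and the absolute sense from the BINOL ligand shielding one face of the bound aldehyde. The step needs ylide formation to win over carbonyl-ylide formation, cyclopropanation and diazo dimerisation (slow addition of 5, the acidic O–H of 2 and the electron-poor acrylate serve this) and aldol trapping to win over the proton shift (the pivalate on 4 and the excess of 4 serve this). Regiochemistry is not in question, since 2 has one O–H and 4 one carbonyl group.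

Step 4
Reactants: 7 threo aldol ester
Product: 8 (1S,2S)-2-{2-bromo-4-[(E)-3-hydroxyprop-1-en-1-yl]-6-methoxyphenoxy}-1-(4-hydroxy-3,5-dimethoxyphenyl)propane-1,3-diol
Conditions: i-Bu2AlH (9 equiv), CH2Cl2, −78 to 0 °C; aq. potassium sodium tartrate (KNaC4H4O6) work-up
Reagents that add atoms: none
Why: i-Bu2AlH reduces the saturated ester and, in 1,2-fashion, the cinnamate to primary alcohols and cleaves the aryl pivalate in the same operation (ester reduction); at low temperature the aluminium aldolate should neither enolise nor fragment, so both stereocentres are kept.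

Step 5
Reactants: 8 the phenolic triol
Product: 9 (1S,2S)-2-{2-bromo-6-methoxy-4-[(E)-3-(triisopropylsilyloxy)prop-1-en-1-yl]phenoxy}-1-[3,5-dimethoxy-4-(triisopropylsilyloxy)phenyl]-3-(triisopropylsilyloxy)propan-1-ol
Conditions: i-Pr3SiCl (3.6 equiv), imidazole, DMAP (cat.), DMF, 0 °C to rt
Reagents that add atoms: triisopropylsilyl chloride, CC(C)[Si](Cl)(C(C)C)C(C)C
Why: silyl ether formation with the bulky chlorosilane should take place at the two primary hydroxyls and the phenol but not at the hindered secondary benzylic hydroxyl, which is left as the only nucleophile for ring closure.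

Step 6
Reactants: 9 the tris(silyl) bromo alcohol
Product: 10 (2S,3S)-2-[3,5-dimethoxy-4-(triisopropylsilyloxy)phenyl]-5-methoxy-3-[(triisopropylsilyloxy)methyl]-7-[(E)-3-(triisopropylsilyloxy)prop-1-en-1-yl]-2,3-dihydro-1,4-benzodioxine
Conditions: CuI (10 mol %), 3,4,7,8-tetramethyl-1,10-phenanthroline (20 mol %), Cs2CO3 (2 equiv), toluene, 110 °C
Reagents that add atoms: none
Why: Ullmann-type intramolecular C–O coupling closes the six-membered dioxane ring at O1–C8a without breaking the carbinol C–O bond, so C2 is retained and the threo chain gives the trans ring, while the triisopropylsilyl ether keeps the primary oxygen, which could close an isomeric six-membered ring, out of play.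

Step 7
Reactants: 10 the tris(silyl) benzodioxine
Product: 11 4-[(2S,3S)-3-(hydroxymethyl)-7-[(E)-3-hydroxyprop-1-en-1-yl]-5-methoxy-2,3-dihydro-1,4-benzodioxin-2-yl]-2,6-dimethoxyphenol
Conditions: Bu4NF (4 equiv), AcOH (4 equiv), THF, 0 °C to rt
Reagents that add atoms: none
Why: fluoride cleaves all three Si–O bonds (desilylation) under buffered, near-neutral conditions that should spare the cinnamyl alcohol and the p-hydroxybenzyl aryl ether at C2.

**Compound list**

1 | 3-bromo-4-hydroxy-5-methoxybenzaldehyde (5-bromovanillin) | COc1cc(C=O)cc(Br)c1O | starting material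
2 | methyl (E)-3-(3-bromo-4-hydroxy-5-methoxyphenyl)prop-2-enoate | COC(=O)/C=C/c1cc(Br)c(O)c(OC)c1 | intermediate
3 | 4-hydroxy-3,5-dimethoxybenzaldehyde (syringaldehyde) | COc1cc(C=O)cc(OC)c1O | starting material
4 | 4-formyl-2,6-dimethoxyphenyl 2,2-dimethylpropanoate | COc1cc(C=O)cc(OC)c1OC(=O)C(C)(C)C | intermediate
5 | ethyl diazoacetate | CCOC(=O)C=[N+]=[N-] | starting material
6 | oxonium ylide from 2 and the carbene of 5 (drawn metal-free; not isolated) | CCOC(=O)[CH-][OH+]c1c(Br)cc(/C=C/C(=O)OC)cc1OC | intermediate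
7 | ethyl (2R,3S)-2-{2-bromo-6-methoxy-4-[(E)-3-methoxy-3-oxoprop-1-en-1-yl]phenoxy}-3-{4-[(2,2-dimethylpropanoyl)oxy]-3,5-dimethoxyphenyl}-3-hydroxypropanoate | COc1cc([C@H](O)[C@@H](Oc2c(Br)cc(/C=C/C(=O)OC)cc2OC)C(=O)OCC)cc(OC)c1OC(=O)C(C)(C)C | intermediate
8 | (1S,2S)-2-{2-bromo-4-[(E)-3-hydroxyprop-1-en-1-yl]-6-methoxyphenoxy}-1-(4-hydroxy-3,5-dimethoxyphenyl)propane-1,3-diol | COc1cc([C@H](O)[C@@H](Oc2c(Br)cc(/C=C/CO)cc2OC)CO)cc(OC)c1O | intermediate
9 | (1S,2S)-2-{2-bromo-6-methoxy-4-[(E)-3-(triisopropylsilyloxy)prop-1-en-1-yl]phenoxy}-1-[3,5-dimethoxy-4-(triisopropylsilyloxy)phenyl]-3-(triisopropylsilyloxy)propan-1-ol | COc1cc([C@H](O)[C@@H](Oc2c(Br)cc(/C=C/CO[Si](C(C)C)(C(C)C)C(C)C)cc2OC)CO[Si](C(C)C)(C(C)C)C(C)C)cc(OC)c1O[Si](C(C)C)(C(C)C)C(C)C | intermediate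
10 | (2S,3S)-2-[3,5-dimethoxy-4-(triisopropylsilyloxy)phenyl]-5-methoxy-3-[(triisopropylsilyloxy)methyl]-7-[(E)-3-(triisopropylsilyloxy)prop-1-en-1-yl]-2,3-dihydro-1,4-benzodioxine | COc1cc([C@@H]2Oc3cc(/C=C/CO[Si](C(C)C)(C(C)C)C(C)C)cc(OC)c3O[C@H]2CO[Si](C(C)C)(C(C)C)C(C)C)cc(OC)c1O[Si](C(C)C)(C(C)C)C(C)C | intermediate
11 | 4-[(2S,3S)-3-(hydroxymethyl)-7-[(E)-3-hydroxyprop-1-en-1-yl]-5-methoxy-2,3-dihydro-1,4-benzodioxin-2-yl]-2,6-dimethoxyphenol | COc1cc([C@@H]2Oc3cc(/C=C/CO)cc(OC)c3O[C@H]2CO)cc(OC)c1O | target

**Step count**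

Total steps: 7. Longest linear sequence: 6 (steps 1, 3, 4, 5, 6, 7); step 2 is a one-step branch.

**Steps most likely to fail**

1. Step 3 (proposed new method). The phenol-derived ylide may undergo the 1,2-proton shift faster than it is trapped by the aldehyde, so that only formal O–H insertion results, or the aldol trapping may proceed with poor diastereo- or enantiocontrol. Fallback by known chemistry, setting out from 2 and 4 and returning at 8: phenol 2 would be alkylated with (R)-4-benzyl-3-(bromoacetyl)-1,3-oxazolidin-2-one (K2CO3, acetone, rt) to give the aryloxyacetyl imide F1. An Evans syn glycolate aldol (Bu2BOTf, i-Pr2NEt, CH2Cl2, −78 °C, then aldehyde 4, buffered H2O2 work-up) should give the syn adduct F2, the (R)-benzyl auxiliary being the one that leads to the (2R,3S) configuration. LiBH4 (THF, MeOH, 0 °C) would remove the auxiliary reductively to give the diol F3, and i-Bu2AlH as in step 4 would reduce the acrylate and take off the pivalate to reach 8.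

2. Step 6. Insertion of copper into the electron-rich, ortho-oxygenated C–Br bond may be slow, so that protodebromination or base-induced silyl transfer (which would free the primary oxygen for closure of the isomeric ring) competes. Fallback, setting out from 9 and returning at 10, closing the ring at C2 instead of C8a: Miyaura borylation of 9 (Pd(dppf)Cl2, bis(pinacolato)diboron, KOAc, dioxane, 80 °C) would give the pinacol boronate F4, and NaBO3·4H2O (THF/H2O, rt) would convert it into the phenol F5. Catalytic camphorsulfonic acid (CH2Cl2, 0 °C) would then ionise the electron-rich benzylic alcohol so that the new phenol closes O1–C2 under thermodynamic control, where the trans (2S,3S) ring is favoured and C3 is untouched, giving 10.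

3. Step 5. The silylation may fail to discriminate among the four hydroxyls: incomplete reaction at the hindered phenol or partial reaction at the secondary hydroxyl. Fallback, setting out from 7 and returning at 9, marking the secondary hydroxyl before the primary ones exist: 7 would be capped (Et3SiOTf, 2,6-lutidine, CH2Cl2, −78 °C) as the triethylsilyl ether F6. i-Bu2AlH as in step 4 would give the phenolic diol F7, and exhaustive silylation (i-Pr3SiCl, imidazole, DMAP, DMF) would give the fully silylated compound F8. The much more labile secondary triethylsilyl ether would then be removed selectively (HF·pyridine buffered with pyridine, THF, 0 °C) to reach 9.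

**Further compounds**

F1 | step 3 | methyl (E)-3-{4-[2-((4R)-4-benzyl-2-oxo-1,3-oxazolidin-3-yl)-2-oxoethoxy]-3-bromo-5-methoxyphenyl}prop-2-enoate | COC(=O)/C=C/c1cc(Br)c(OCC(=O)N2[C@H](Cc3ccccc3)COC2=O)c(OC)c1
F2 | step 3 | syn aldol adduct, (4R)-4-benzyl-3-[(2R,3S)-2-aryloxy-3-hydroxy-3-aryl-propanoyl]-1,3-oxazolidin-2-one with the aryloxy and aryl groups of 7 | COc1cc([C@H](O)[C@@H](Oc2c(Br)cc(/C=C/C(=O)OC)cc2OC)C(=O)N2[C@H](Cc3ccccc3)COC2=O)cc(OC)c1OC(=O)C(C)(C)C
F3 | step 3 | methyl (E)-3-{3-bromo-4-[(1S,2S)-1-(3,5-dimethoxy-4-pivaloyloxyphenyl)-1,3-dihydroxypropan-2-yloxy]-5-methoxyphenyl}prop-2-enoate | COc1cc([C@H](O)[C@@H](Oc2c(Br)cc(/C=C/C(=O)OC)cc2OC)CO)cc(OC)c1OC(=O)C(C)(C)C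
F4 | step 6 | pinacol boronate of 9 (Bpin in place of Br at the future C8a; 1S,2S) | COc1cc([C@H](O)[C@@H](Oc2c(B3OC(C)(C)C(C)(C)O3)cc(/C=C/CO[Si](C(C)C)(C(C)C)C(C)C)cc2OC)CO[Si](C(C)C)(C(C)C)C(C)C)cc(OC)c1O[Si](C(C)C)(C(C)C)C(C)C
F5 | step 6 | phenol corresponding to 9 (OH in place of Br at the future C8a; 1S,2S) | COc1cc([C@H](O)[C@@H](Oc2c(O)cc(/C=C/CO[Si](C(C)C)(C(C)C)C(C)C)cc2OC)CO[Si](C(C)C)(C(C)C)C(C)C)cc(OC)c1O[Si](C(C)C)(C(C)C)C(C)C
F6 | step 5 | O-triethylsilyl ether of 7 at the secondary hydroxyl (2R,3S) | COc1cc([C@H](O[Si](CC)(CC)CC)[C@@H](Oc2c(Br)cc(/C=C/C(=O)OC)cc2OC)C(=O)OCC)cc(OC)c1OC(=O)C(C)(C)C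
F7 | step 5 | 8 carrying a triethylsilyl ether at the secondary hydroxyl (1S,2S) | COc1cc([C@H](O[Si](CC)(CC)CC)[C@@H](Oc2c(Br)cc(/C=C/CO)cc2OC)CO)cc(OC)c1O
F8 | step 5 | 9 carrying a triethylsilyl ether at the secondary hydroxyl (1S,2S) | COc1cc([C@H](O[Si](CC)(CC)CC)[C@@H](Oc2c(Br)cc(/C=C/CO[Si](C(C)C)(C(C)C)C(C)C)cc2OC)CO[Si](C(C)C)(C(C)C)C(C)C)cc(OC)c1O[Si](C(C)C)(C(C)C)C(C)C
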